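Numbering: indole N1–C7a (OH on C4, Br on C6); pyrimidine N1'–C6' (Br on C2', NH2 on C4', C5' bonded to C3). The enabling feature is ring A: oxygen on C4 beside the fusion atom C3a, an exchangeable heteroatom site on C6 meta to it, and plain C–H at C5 and C7. A ketene/heteroatom-alkyne benzannulation writes exactly this pattern.
Late cuts: the O–CH3 protecting group at C4, C4'–N (SNAr with NH3), C2'–Br and C4'–Br (from a uracil masked as the 2,4-dimethoxypyrimidine), and C6–Br (from C6–N by Sandmeyer exchange).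
Core cut: C7a–C7, C7–C6, C5–C4 and C4–C3a, which splits ring A into a 4-pyrimidinylpyrrol-2-yl diazo ketone and a terminal ynamide. The last cut is the C3–C5' biaryl bond (Suzuki–Miyaura).
Forward: the pyrrole (ring B) and pyrimidine (ring C) are bought and joined first, and the methyl ketone is turned into the diazo ketone. Ring A is the only ring built; after it come C4–O capping, N-to-Br exchange at C6, uracil unmasking, N1 release, C2'/C4' bromination, C4' amination and C4–O release.
Stereochemistry: the target has no stereocentre and no configured double bond. The sp3 centres of two transient intermediates disappear on aromatisation.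

Key step: step 6

Remark: benzyl N-benzylcarbamate is taken to be a catalogue compound, and the C3–C5' axis is treated as freely rotating, so the target is handled as achiral.

Step 1
Reactants: 1 1-(4-bromo-1H-pyrrol-2-yl)ethanone
Product: 2 1-[4-bromo-1-(4-methylbenzenesulfonyl)pyrrol-2-yl]ethanone
Conditions: NaH, TsCl, THF, 0 °C to rt
Reagents that add atoms: 4-methylbenzenesulfonyl chloride (TsCl), Cc1ccc(S(=O)(=O)Cl)cc1
Why: N-sulfonylation of the acidic 2-acylpyrrole N–H is routine, and installing the tosyl group before the cross-coupling suppresses the hydrodebromination that unprotected 4-bromo-2-acylpyrroles tend to suffer under palladium catalysis.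

Step 2
Reactants: 2 1-[4-bromo-1-(4-methylbenzenesulfonyl)pyrrol-2-yl]ethanone; 3 (2,4-dimethoxypyrimidin-5-yl)boronic acid
Product: 4 1-[4-(2,4-dimethoxypyrimidin-5-yl)-1-(4-methylbenzenesulfonyl)pyrrol-2-yl]ethanone
Conditions: Pd(dppf)Cl2 (5 mol %), K3PO4, 1,4-dioxane–H2O, 80 °C
Reagents that add atoms: none
Why: In this Suzuki–Miyaura coupling the electron-poor C4–Br bond of the N-sulfonyl acylpyrrole adds readily to zerovalent palladium and the boronic acid is a standard partner, which sets the future C3–C5' bond.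

Step 3
Reactants: 4 1-[4-(2,4-dimethoxypyrimidin-5-yl)-1-(4-methylbenzenesulfonyl)pyrrol-2-yl]ethanone
Product: 6 2-diazo-1-[4-(2,4-dimethoxypyrimidin-5-yl)-1-(4-methylbenzenesulfonyl)pyrrol-2-yl]ethan-1-one, via trifluoroacetyl diketone 5 (not isolated)
Conditions: LiN(SiMe3)2, THF, −78 °C, then CF3CO2CH2CF3; aq HCl wash; MsN3, Et3N, H2O, MeCN, rt
Reagents that add atoms: methanesulfonyl azide, CS(=O)(=O)N=[N+]=[N-] (both diazo nitrogens); 2,2,2-trifluoroethyl trifluoroacetate, O=C(OCC(F)(F)F)C(F)(F)F (trifluoroacetyl group of 5 only, lost again)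
Why: In this detrifluoroacetylative diazo transfer the lithium enolate of the methyl ketone is acylated to the activated 1,3-diketone 5, which takes the diazo group from the sulfonyl azide (Regitz-type transfer) and sheds the trifluoroacetyl group, a sequence designed for methyl ketones that resist direct diazo transfer.

Step 4
Reactants: 7 benzyl N-benzylcarbamate; 8 (bromoethynyl)triisopropylsilane
Product: 9 benzyl N-benzyl-N-[(triisopropylsilyl)ethynyl]carbamate
Conditions: CuSO4·5H2O (10 mol %), 1,10-phenanthroline (20 mol %), K3PO4, toluene, 80 °C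
Reagents that add atoms: none
Why: Copper-catalysed N-alkynylation of a carbamate with a bromoalkyne (Ullmann-type C–N coupling) is the standard entry to ynamides, and the bulky silyl group holds back alkyne homocoupling.

Step 5
Reactants: 9 benzyl N-benzyl-N-[(triisopropylsilyl)ethynyl]carbamate
Product: 10 benzyl N-benzyl-N-ethynylcarbamate
Conditions: Bu4NF, wet THF, 0 °C
Reagents that add atoms: none
Why: Fluoride-induced protodesilylation of the C(sp)–Si bond is fast at 0 °C and leaves the carbamate and the ynamide triple bond untouched.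

Step 6
Reactants: 6 2-diazo-1-[4-(2,4-dimethoxypyrimidin-5-yl)-1-(4-methylbenzenesulfonyl)pyrrol-2-yl]ethan-1-one; 10 benzyl N-benzyl-N-ethynylcarbamate
Product: 15 benzyl N-benzyl-N-[3-(2,4-dimethoxypyrimidin-5-yl)-4-hydroxy-1-(4-methylbenzenesulfonyl)indol-6-yl]carbamate, via pyrrolylketene 11 (not isolated), via aminocyclobutenone 12 (not isolated), via dienylketene 13 (not isolated), via cyclohexadienone 14 (not isolated)
Conditions: 10 (1.2 equiv), hν (medium-pressure Hg lamp, Pyrex filter), CH2Cl2, rt; then toluene, 110 °C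
Reagents that add atoms: none
Why: Light expels N2 from 6 and the pyrrol-2-yl group shifts to the former diazo carbon (photo-Wolff rearrangement, C7a–C7) to give ketene 11, whose carbonyl carbon is attacked by the unsubstituted, nucleophilic alkyne carbon of 10 in a (2+2) cycloaddition (C5–C4 and C7–C6) leading to 12. Heating opens 12 in a reversible 4π electrocyclic reaction to 13, and ring A closes by 6π electrocyclisation of the ketene carbon onto pyrrole C3 (C4–C3a), after which 14 tautomerises to the phenol. This is the diazo ketone variant of the Danheiser benzannulation, a reaction type established for aryl and heteroaryl diazo ketones with ynamides. No stereocentre remains, because the single sp3 centres of 12 and 14 are erased on ring opening and aromatisation. Two regiochemical choices matter: the cycloaddition is steered by the nitrogen polarisation of the ynamide (N ends on C6, H on C5), and the closure has only one option because the ketene-bearing pyrrole C2 has C3 as its sole carbon neighbour, the other being the sulfonylated nitrogen. The filtered light spares the sulfonamide and benzyl chromophores, and the slight excess of 10 limits acylation of phenol 15 by 11.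

Step 7
Reactants: 15 benzyl N-benzyl-N-[3-(2,4-dimethoxypyrimidin-5-yl)-4-hydroxy-1-(4-methylbenzenesulfonyl)indol-6-yl]carbamate
Product: 16 benzyl N-benzyl-N-[3-(2,4-dimethoxypyrimidin-5-yl)-4-methoxy-1-(4-methylbenzenesulfonyl)indol-6-yl]carbamate
Conditions: MeI, K2CO3, DMF, rt
Reagents that add atoms: iodomethane, CI
Why: Williamson-type O-alkylation of the only acidic site, the C4 phenol, gives a methyl ether that withstands hydrogenolysis, diazotisation, hot acid, hydroxide and POBr3.

Step 8
Reactants: 16 benzyl N-benzyl-N-[3-(2,4-dimethoxypyrimidin-5-yl)-4-methoxy-1-(4-methylbenzenesulfonyl)indol-6-yl]carbamate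
Product: 18 3-(2,4-dimethoxypyrimidin-5-yl)-4-methoxy-1-(4-methylbenzenesulfonyl)indol-6-amine, via N-benzylaniline 17 (not isolated)
Conditions: H2 (1 atm), Pd(OH)2/C, EtOH–EtOAc, rt
Reagents that add atoms: none
Why: Catalytic hydrogenolysis cleaves both benzylic bonds in one operation, first the carbamate C–O bond (with loss of CO2) and then the N-benzyl bond of 17, at a stage where the molecule holds no carbon–halogen bond.

Step 9
Reactants: 18 3-(2,4-dimethoxypyrimidin-5-yl)-4-methoxy-1-(4-methylbenzenesulfonyl)indol-6-amine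
Product: 20 6-bromo-3-(2,4-dimethoxypyrimidin-5-yl)-4-methoxy-1-(4-methylbenzenesulfonyl)indole, via diazonium bromide 19 (not isolated)
Conditions: NaNO2, 48% aq HBr, MeCN, 0 °C; then CuBr, 0 °C to rt
Reagents that add atoms: hydrogen bromide, Br (the C6 bromine); sodium nitrite, [Na+].[O-]N=O (outer nitrogen of 19 only, lost as N2)
Why: The Sandmeyer reaction (diazotisation in strong acid, then bromide transfer mediated by monovalent copper) exchanges the only amino group in the molecule for bromine, because the pyrimidine is still in its amine-free dimethoxy form and the tosyl group blocks N1 against nitrosation.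

Step 10
Reactants: 20 6-bromo-3-(2,4-dimethoxypyrimidin-5-yl)-4-methoxy-1-(4-methylbenzenesulfonyl)indole
Product: 21 5-[6-bromo-4-methoxy-1-(4-methylbenzenesulfonyl)indol-3-yl]pyrimidine-2,4(1H,3H)-dione
Conditions: 6 M aq HCl, 1,4-dioxane, 100 °C
Reagents that add atoms: water, O
Why: Acid hydrolysis of the two lactim (imidate) ethers is the usual unmasking of 2,4-dimethoxypyrimidines to uracils, the aryl methyl ether is inert, and the tosyl group shields the methoxyindole from acid-induced oligomerisation.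

Step 11
Reactants: 21 5-[6-bromo-4-methoxy-1-(4-methylbenzenesulfonyl)indol-3-yl]pyrimidine-2,4(1H,3H)-dione
Product: 22 5-(6-bromo-4-methoxy-1H-indol-3-yl)pyrimidine-2,4(1H,3H)-dione
Conditions: NaOH, 1,4-dioxane–H2O, 80 °C; then neutralise
Reagents that add atoms: none
Why: In this sulfonamide hydrolysis hydroxide attacks the sulfonyl sulfur and expels the bromine-stabilised indolide, and omitting an alcohol cosolvent avoids an alkyl tosylate that could alkylate the uracil or indole anion.

Step 12
Reactants: 22 5-(6-bromo-4-methoxy-1H-indol-3-yl)pyrimidine-2,4(1H,3H)-dione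
Product: 23 6-bromo-3-(2,4-dibromopyrimidin-5-yl)-4-methoxy-1H-indole
Conditions: POBr3, PhNMe2, toluene, 110 °C; then ice water
Reagents that add atoms: phosphorus oxybromide, O=P(Br)(Br)Br
Why: Deoxybromination through O-phosphorylated lactims and bromide addition–elimination is the standard way from uracils to 2,4-dibromopyrimidines, and the aniline base takes up HBr and stray bromine so that the C4 ether and indole C2 should stay intact.

Step 13
Reactants: 23 6-bromo-3-(2,4-dibromopyrimidin-5-yl)-4-methoxy-1H-indole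
Product: 24 2-bromo-5-(6-bromo-4-methoxy-1H-indol-3-yl)pyrimidin-4-amine
Conditions: NH3 (2 M in i-PrOH), sealed tube, 60 °C
Reagents that add atoms: ammonia, N
Why: Nucleophilic aromatic substitution of 2,4-dihalopyrimidines by the small nucleophile ammonia prefers C4', where the Meisenheimer adduct is para-quinoid, and the new amino group then deactivates C2' against a second substitution.

Step 14
Reactants: 24 2-bromo-5-(6-bromo-4-methoxy-1H-indol-3-yl)pyrimidin-4-amine
Product: 25 3-(4-amino-2-bromopyrimidin-5-yl)-6-bromo-1H-indol-4-ol (target)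
Conditions: BBr3 (excess), CH2Cl2, −78 °C to rt; then H2O
Reagents that add atoms: none
Why: Lewis acid ether cleavage with BBr3 removes the last protecting group, the excess reagent compensates for binding to the basic nitrogens, and any halide exchange at C2' is degenerate because bromide is the only halide present.

Compound list
1 | 1-(4-bromo-1H-pyrrol-2-yl)ethanone | CC(=O)c1cc(Br)c[nH]1 | starting material
2 | 1-[4-bromo-1-(4-methylbenzenesulfonyl)pyrrol-2-yl]ethanone | CC(=O)c1cc(Br)cn1S(=O)(=O)c1ccc(C)cc1 | intermediate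
3 | (2,4-dimethoxypyrimidin-5-yl)boronic acid | COc1ncc(B(O)O)c(OC)n1 | starting material
4 | 1-[4-(2,4-dimethoxypyrimidin-5-yl)-1-(4-methylbenzenesulfonyl)pyrrol-2-yl]ethanone | COc1ncc(-c2cc(C(C)=O)n(S(=O)(=O)c3ccc(C)cc3)c2)c(OC)n1 | intermediate
5 | 1-[4-(2,4-dimethoxypyrimidin-5-yl)-1-(4-methylbenzenesulfonyl)pyrrol-2-yl]-4,4,4-trifluorobutane-1,3-dione | COc1ncc(-c2cc(C(=O)CC(=O)C(F)(F)F)n(S(=O)(=O)c3ccc(C)cc3)c2)c(OC)n1 | intermediate (not isolated)
6 | 2-diazo-1-[4-(2,4-dimethoxypyrimidin-5-yl)-1-(4-methylbenzenesulfonyl)pyrrol-2-yl]ethan-1-one | COc1ncc(-c2cc(C(=O)C=[N+]=[N-])n(S(=O)(=O)c3ccc(C)cc3)c2)c(OC)n1 | intermediate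
7 | benzyl N-benzylcarbamate | O=C(NCc1ccccc1)OCc1ccccc1 | starting material
8 | (bromoethynyl)triisopropylsilane | CC(C)[Si](C#CBr)(C(C)C)C(C)C | starting material
9 | benzyl N-benzyl-N-[(triisopropylsilyl)ethynyl]carbamate | CC(C)[Si](C#CN(Cc1ccccc1)C(=O)OCc1ccccc1)(C(C)C)C(C)C | intermediate
10 | benzyl N-benzyl-N-ethynylcarbamate | C#CN(Cc1ccccc1)C(=O)OCc1ccccc1 | intermediate
11 | [4-(2,4-dimethoxypyrimidin-5-yl)-1-(4-methylbenzenesulfonyl)pyrrol-2-yl]ketene | COc1ncc(-c2cc(C=C=O)n(S(=O)(=O)c3ccc(C)cc3)c2)c(OC)n1 | intermediate (not isolated)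
12 | benzyl N-benzyl-N-{4-[4-(2,4-dimethoxypyrimidin-5-yl)-1-(4-methylbenzenesulfonyl)pyrrol-2-yl]-3-oxocyclobut-1-en-1-yl}carbamate (racemic) | O=C1C=C(N(Cc2ccccc2)C(=O)OCc2ccccc2)C1c1cc(-c2cnc(OC)nc2OC)cn1S(=O)(=O)c1ccc(C)cc1 | intermediate (not isolated)
13 | benzyl N-benzyl-N-{1-[4-(2,4-dimethoxypyrimidin-5-yl)-1-(4-methylbenzenesulfonyl)pyrrol-2-yl]-4-oxobuta-1,3-dien-2-yl}carbamate, pyrrolyl group cis to the ketenyl carbon | O=C=C/C(N(Cc1ccccc1)C(=O)OCc1ccccc1)=C\c1cc(-c2cnc(OC)nc2OC)cn1S(=O)(=O)c1ccc(C)cc1 | intermediate (not isolated)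
14 | benzyl N-benzyl-N-[3-(2,4-dimethoxypyrimidin-5-yl)-1-(4-methylbenzenesulfonyl)-4-oxo-3a,4-dihydroindol-6-yl]carbamate (racemic) | O=C1C=C(N(Cc2ccccc2)C(=O)OCc2ccccc2)C=C2N(S(=O)(=O)c3ccc(C)cc3)C=C(c3cnc(OC)nc3OC)C12 | intermediate (not isolated)
15 | benzyl N-benzyl-N-[3-(2,4-dimethoxypyrimidin-5-yl)-4-hydroxy-1-(4-methylbenzenesulfonyl)indol-6-yl]carbamate | COc1ncc(-c2cn(S(=O)(=O)c3ccc(C)cc3)c3cc(N(Cc4ccccc4)C(=O)OCc4ccccc4)cc(O)c23)c(OC)n1 | intermediate
16 | benzyl N-benzyl-N-[3-(2,4-dimethoxypyrimidin-5-yl)-4-methoxy-1-(4-methylbenzenesulfonyl)indol-6-yl]carbamate | COc1ncc(-c2cn(S(=O)(=O)c3ccc(C)cc3)c3cc(N(Cc4ccccc4)C(=O)OCc4ccccc4)cc(OC)c23)c(OC)n1 | intermediate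
17 | N-benzyl-3-(2,4-dimethoxypyrimidin-5-yl)-4-methoxy-1-(4-methylbenzenesulfonyl)indol-6-amine | COc1ncc(-c2cn(S(=O)(=O)c3ccc(C)cc3)c3cc(NCc4ccccc4)cc(OC)c23)c(OC)n1 | intermediate (not isolated)
18 | 3-(2,4-dimethoxypyrimidin-5-yl)-4-methoxy-1-(4-methylbenzenesulfonyl)indol-6-amine | COc1ncc(-c2cn(S(=O)(=O)c3ccc(C)cc3)c3cc(N)cc(OC)c23)c(OC)n1 | intermediate
19 | 3-(2,4-dimethoxypyrimidin-5-yl)-4-methoxy-1-(4-methylbenzenesulfonyl)indole-6-diazonium bromide | COc1ncc(-c2cn(S(=O)(=O)c3ccc(C)cc3)c3cc([N+]#N)cc(OC)c23)c(OC)n1.[Br-] | intermediate (not isolated)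
20 | 6-bromo-3-(2,4-dimethoxypyrimidin-5-yl)-4-methoxy-1-(4-methylbenzenesulfonyl)indole | COc1ncc(-c2cn(S(=O)(=O)c3ccc(C)cc3)c3cc(Br)cc(OC)c23)c(OC)n1 | intermediate
21 | 5-[6-bromo-4-methoxy-1-(4-methylbenzenesulfonyl)indol-3-yl]pyrimidine-2,4(1H,3H)-dione | COc1cc(Br)cc2c1c(-c1c[nH]c(=O)[nH]c1=O)cn2S(=O)(=O)c1ccc(C)cc1 | intermediate
22 | 5-(6-bromo-4-methoxy-1H-indol-3-yl)pyrimidine-2,4(1H,3H)-dione | COc1cc(Br)cc2[nH]cc(-c3c[nH]c(=O)[nH]c3=O)c12 | intermediate
23 | 6-bromo-3-(2,4-dibromopyrimidin-5-yl)-4-methoxy-1H-indole | COc1cc(Br)cc2[nH]cc(-c3cnc(Br)nc3Br)c12 | intermediate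
24 | 2-bromo-5-(6-bromo-4-methoxy-1H-indol-3-yl)pyrimidin-4-amine | COc1cc(Br)cc2[nH]cc(-c3cnc(Br)nc3N)c12 | intermediate
25 | 3-(4-amino-2-bromopyrimidin-5-yl)-6-bromo-1H-indol-4-ol | Nc1nc(Br)ncc1-c1c[nH]c2cc(Br)cc(O)c12 | target

Total step count: 14.
Longest linear sequence: 12 steps (steps 1–3 and 6–14, from 1). The ynamide branch (steps 4 and 5) joins at step 6.

Steps most likely to fail

Step 6. The pyrimidinyl group next to pyrrole C3 crowds the forming C4–C3a bond, so the 6π closure may be slow. The ketenes would then be lost by dimerisation or by acylating the product phenol, and the terminal ynamide may degrade during long irradiation.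
The fallback postpones the biaryl bond so that only a bromine flanks the closing position. Starting from 2, trifluoroacetylation as in step 3 gives 1-[4-bromo-1-(4-methylbenzenesulfonyl)pyrrol-2-yl]-4,4,4-trifluorobutane-1,3-dione F1, and diazo transfer gives 1-[4-bromo-1-(4-methylbenzenesulfonyl)pyrrol-2-yl]-2-diazoethan-1-one F2. Irradiation and heating with 10 should give benzyl N-benzyl-N-[3-bromo-4-hydroxy-1-(4-methylbenzenesulfonyl)indol-6-yl]carbamate F3. MeI and K2CO3 then give benzyl N-benzyl-N-[3-bromo-4-methoxy-1-(4-methylbenzenesulfonyl)indol-6-yl]carbamate F4. Suzuki–Miyaura coupling of F4 with 3 (Pd(OAc)2, SPhos, K3PO4, toluene–H2O) rejoins the route at 16.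

Step 9. The ring of 18 is activated at C5 and C7 by both the amine and the C4 methoxy group. Azo coupling of the diazonium ion with unreacted amine, ring bromination or nitrosation, hydrodediazoniation, and partial hydrolysis of the methoxypyrimidine in aqueous HBr can all compete.
The fallback passes through a carbon–boron bond under acid-free conditions. Starting from 18, deaminative borylation (t-BuONO, bis(pinacolato)diboron, MeCN, rt) gives 3-(2,4-dimethoxypyrimidin-5-yl)-4-methoxy-1-(4-methylbenzenesulfonyl)-6-(4,4,5,5-tetramethyl-1,3,2-dioxaborolan-2-yl)indole F5. Bromodeboronation with CuBr2 in MeOH–H2O at 80 °C rejoins the route at 20.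

Step 12. The uracil is poorly soluble, so conversion may stall. Hot POBr3 can release bromine that attacks the unprotected indole at C2, and HBr can begin to cleave the C4 ether.
The fallback separates activation from bromide introduction. Starting from 22, POCl3 with PhNMe2 at reflux serves as its own solvent, releases no free halogen, and gives 6-bromo-3-(2,4-dichloropyrimidin-5-yl)-4-methoxy-1H-indole F6. Halogen exchange on this soluble, purified dichloride with Me3SiBr in propionitrile at reflux rejoins the route at 23.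

Further compounds
F1 | step 6 | 1-[4-bromo-1-(4-methylbenzenesulfonyl)pyrrol-2-yl]-4,4,4-trifluorobutane-1,3-dione | O=C(CC(=O)C(F)(F)F)c1cc(Br)cn1S(=O)(=O)c1ccc(C)cc1
F2 | step 6 | 1-[4-bromo-1-(4-methylbenzenesulfonyl)pyrrol-2-yl]-2-diazoethan-1-one | [N-]=[N+]=CC(=O)c1cc(Br)cn1S(=O)(=O)c1ccc(C)cc1
F3 | step 6 | benzyl N-benzyl-N-[3-bromo-4-hydroxy-1-(4-methylbenzenesulfonyl)indol-6-yl]carbamate | Oc1cc(N(Cc2ccccc2)C(=O)OCc2ccccc2)cc2c1c(Br)cn2S(=O)(=O)c1ccc(C)cc1
F4 | step 6 | benzyl N-benzyl-N-[3-bromo-4-methoxy-1-(4-methylbenzenesulfonyl)indol-6-yl]carbamate | COc1cc(N(Cc2ccccc2)C(=O)OCc2ccccc2)cc2c1c(Br)cn2S(=O)(=O)c1ccc(C)cc1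
F5 | step 9 | 3-(2,4-dimethoxypyrimidin-5-yl)-4-methoxy-1-(4-methylbenzenesulfonyl)-6-(4,4,5,5-tetramethyl-1,3,2-dioxaborolan-2-yl)indole | COc1ncc(-c2cn(S(=O)(=O)c3ccc(C)cc3)c3cc(B4OC(C)(C)C(C)(C)O4)cc(OC)c23)c(OC)n1
F6 | step 12 | 6-bromo-3-(2,4-dichloropyrimidin-5-yl)-4-methoxy-1H-indole | COc1cc(Br)cc2[nH]cc(-c3cnc(Cl)nc3Cl)c12
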